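## Structural features

The target is a diaryl ketone built from two aromatic rings and has no stereocentre, so no stereochemical relationship has to be controlled. Ring A is a benzene with four contiguous substituents: the ketone at C1, hydroxyl groups at C2 and C4, and a 4-methylpentyl chain at C3 between the two oxygens; C5 and C6 carry hydrogen. Ring B is a 1H-pyrrole bonded through its C2, with chlorine at C4 and C5 and a free N–H. The rings are joined only through the carbonyl carbon, which is bonded to ring A C1 and ring B C2. The fragile elements are the electron-rich resorcinol (easily oxidised and halogenated at C5), the pyrrole (sensitive to strong acid and oxidants), and the two C–Cl bonds, which exclude hydrogenolysis and are best absent while zerovalent palladium is present. The real difficulty is regiochemical: the ketone must sit ortho to one oxygen and para to the other, the chain must sit between the oxygens, and two chlorines must enter pyrrole C4 and C5 without touching ring A C5. The key step exploits the fact that the carbonyl carbon is the single atom bridging ring A C1 and ring B C2, so it can be introduced as carbon monoxide between an aryl iodide and a pyrrol-2-yl boron compound.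

## Logic of the disconnections

**11 to 10.** The two phenols of 11 are traced back to the methyl ethers of 10, so the forward step breaks two O–CH3 bonds. Methyl ethers are chosen because they survive an aryllithium, the basic palladium coupling and the acid released during chlorination. The gain is that every intermediate is non-acidic and not prone to oxidation. The demand is an ether cleavage at the end that spares the C–Cl bonds, the ketone and the pyrrole.

**10 to 9.** The C4–Cl and C5–Cl bonds of ring B are cut. The 2-acyl group directs electrophiles to exactly these two positions, and leaving chlorine out until now keeps carbon–halogen bonds other than C–I away from the palladium step. The gain is an unsubstituted pyrrole unit. The demand is that the pyrrole must react faster than ring A C5 and that the reaction stops after two chlorines.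

**9 to 8.** The N–C(O) bond of the carbamate is cut. The carbamate is needed only to stabilise the boron partner, while the free N–H pyrrole is the more nucleophilic substrate for chlorination. The gain is a direct link to the product of the key step. The demand is a removal that does not generate electrophiles next to the electron-rich ring A.

**8 to 5, 6 and 7.** Both C–C bonds at the carbonyl carbon are cut, the one to ring A C1 and the one to ring B C2. This is the only junction between the rings, and cutting here gives three simple components. The position of the ketone on ring A is decided by the position of iodine in 5, not by the directing effects of an acylation. The demand is that insertion of 6 must precede transfer of the pyrrolyl group, and that 7 must survive long enough to transmetalate.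

**5 to 4.** The C–I bond is cut. The two open positions of 4 that are ortho to one methoxy group and para to the other are equivalent by symmetry, so electrophilic iodination can give only one mono-iodide. The demand is to stop at mono-substitution.

**4 to 1 and 2, via 3.** The bond between ring A C3 and the first CH2 of the chain is cut. The hydrogen between the two methoxy groups of 1 is the most acidic, so metalation gives 3 at that position only, and 2 is an unhindered primary electrophile. The gain is two commercial starting materials. The demand is substitution in preference to elimination.

## Other disconnections considered

**Alternative 1:** The cut runs through ring A, at C1–C2 and C5–C6. Ring A C2 to C5, with the chain and both oxygens, would come from the diene 1-methoxy-2-(4-methylpentyl)-1,3-bis(trimethylsilyloxy)buta-1,3-diene A2. Ring A C1 and C6, the carbonyl group and ring B would come from the ynone 1-(4,5-dichloro-1-tosylpyrrol-2-yl)prop-2-yn-1-one A3.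

- Forward key step: the CH2 terminus of A2 adds to the terminal alkyne carbon of A3, the ketene acetal carbon closes onto the acyl-bearing alkyne carbon, and acidic work-up removes methanol and both silyl groups. This should give the N-tosyl resorcinol ketone A1, and mild basic desulfonylation would then give 11.
- In favour: ring A would be formed fully substituted with free hydroxyls, and the polarity match places the ketone ortho to one oxygen and para to the other. The chlorines are present from the start, so neither a chlorination beside an activated arene nor a BBr3 step is needed. On both of these points the alternative is better than the chosen plan.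
- Against: A2 has a fully substituted ketene acetal terminus next to the chain, is hindered, sensitive to hydrolysis and is expected to be a mixture of double-bond isomers. A3 is a strongly electrophilic terminal ynone, prone to conjugate addition and polymerisation. If the addition is stepwise, the open-chain adduct could fail to close or could close through oxygen to a pyranone. Both A2 and A3 need their own multistep preparations.
- Comparison: on structure the two plans are equal, since the chosen plan fixes the same pattern through the symmetry of 4 and ortho/para direction. On mechanism, a polar cycloaddition cascade with two sensitive partners stands against a palladium cycle whose main competitor is held back by the substrate's own electronics. On step economy, the alternative probably needs eight or more steps in total against six, but its longest linear sequence could be shorter, which is a point in its favour.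

**Alternative 2:** Ring B is traced back to a pyridine. The N–C5 bond of the pyrrole is opened and the ketone carbon is returned to the ring as pyridine C6, which leads to 2,3-dichloro-6-[2,4-dimethoxy-3-(4-methylpentyl)phenyl]pyridine 1-oxide A5.

- Forward key step: irradiation of A5 would move oxygen from nitrogen to C6, break N–C6 and join nitrogen to the former C5. This should give (4,5-dichloro-1H-pyrrol-2-yl)[2,4-dimethoxy-3-(4-methylpentyl)phenyl]methanone A4, which is the same compound as 10 and one ether cleavage away from 11.
- In favour: both chlorines come from the pyridine unit in fixed positions, so no pyrrole chlorination and no N-protecting group are needed, which is better than the chosen plan. A5 could be assembled from 5 by an ordinary biaryl cross-coupling and N-oxidation, which is more routine than a carbonylative coupling and avoids CO.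
- Against: ring contractions of excited pyridine N-oxides compete with deoxygenation and with rearrangement to hydroxypyridines, pyridones and oxazepines. The oxygen can shift to either carbon flanking nitrogen, and only the shift to the aryl-bearing carbon gives the wanted skeleton. The aryl C–Cl bonds are photolabile, and the electron-rich dimethoxyaryl group can divert the excited state.
- Comparison: on structure the alternative places the chlorines more securely. On mechanism, an excited-state rearrangement offers few handles for steering product partition, whereas the catalytic cycle of the chosen plan can be tuned through CO pressure, base and ligand. On step economy the two are about equal, at six to seven steps, and both end with the same ether cleavage.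

**Alternative 3:** Ring B is cut at N–C5 and C2–C3. This gives the aminoketone 2-amino-1-[2,4-dimethoxy-3-(4-methylpentyl)phenyl]ethan-1-one hydrochloride A7 and the salt 2-chloro-1,3-bis(dimethylamino)trimethinium hexafluorophosphate A8.

- Forward key step: the amine of A7 exchanges with one dimethylamino terminus of A8, the methylene between nitrogen and the ketone attacks the other iminium carbon, and loss of dimethylamine aromatises the ring. This should give (4-chloro-1H-pyrrol-2-yl)[2,4-dimethoxy-3-(4-methylpentyl)phenyl]methanone A6. Chlorination at C5 and ether cleavage would complete the synthesis.
- In favour: the C4 chlorine is built in with unambiguous regiochemistry, and only one further chlorine has to be introduced, at the most reactive remaining pyrrole position. This lowers the risk of over-chlorination and is a better point than in the chosen plan. A8 is a stable salt, and no palladium, CO or boron reagent is needed.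
- Against: A7 has to be made from 4 by Friedel–Crafts chloroacetylation with AlCl3, which may cleave the ortho ether, followed by amination in one or two steps. The free base of A7 self-condenses readily, so it must be released only in the presence of A8. A chlorination of the pyrrole next to the activated ring A and the same final ether cleavage remain.
- Comparison: on structure, the alternative controls one chlorine better, but it places the ketone on ring A by an acylation, where the chosen plan uses a position-defined iodide. On mechanism, it is a two-component ionic condensation and simpler to run than a three-component catalytic coupling. On step economy it is equal, at six to seven steps.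

Key step: step 3

Remark on the chemistry: lithiation and alkylation are run in one flask and counted as one step. The structures of the coupling partners and of the coupling product were checked atom by atom against the target and needed no correction. The one design change is that the Boc group is removed by methoxide and not by acid, so that no tert-butyl cation is formed beside ring A.

Step 1
Reactants: 1 1,3-dimethoxybenzene; 2 1-bromo-4-methylpentane
Product: 4 1,3-dimethoxy-2-(4-methylpentyl)benzene, via 2,6-dimethoxyphenyllithium 3 (not isolated)
Conditions: n-BuLi, THF, 0 °C to rt; then 2, 0 °C to 50 °C
Reagents that add atoms: none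
Why: Directed ortho-metalation followed by SN2 alkylation; both methoxy groups coordinate lithium and acidify the hydrogen between them, so deprotonation should occur only there, and the primary bromide, branched only at a remote carbon, should be substituted cleanly.

Step 2
Reactants: 4 1,3-dimethoxy-2-(4-methylpentyl)benzene
Product: 5 1-iodo-2,4-dimethoxy-3-(4-methylpentyl)benzene
Conditions: NIS (1.05 equiv), TFA (cat.), MeCN, 0 °C to rt
Reagents that add atoms: N-iodosuccinimide, O=C1CCC(=O)N1I
Why: Electrophilic aromatic iodination; the two positions ortho to one methoxy group and para to the other are equivalent by symmetry and the remaining position is meta to both, so a single mono-iodide is expected, and the stoichiometry limits di-iodination.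

Step 3
Reactants: 5 1-iodo-2,4-dimethoxy-3-(4-methylpentyl)benzene; 6 carbon monoxide; 7 N-Boc-pyrrol-2-ylboronic acid
Product: 8 tert-butyl 2-[2,4-dimethoxy-3-(4-methylpentyl)benzoyl]pyrrole-1-carboxylate
Conditions: PdCl2(PPh3)2 (3 mol%), K2CO3 (3 equiv), CO (1 atm), anisole, 80 °C
Reagents that add atoms: none
Why: This is a carbonylative Suzuki–Miyaura coupling, a known reaction type for ortho-substituted aryl iodides and heteroarylboronic acids. PdCl2(PPh3)2 is reduced in the flask to zerovalent palladium, which inserts into the C–I bond of 5 to give an arylpalladium iodide of divalent palladium. CO (6) then coordinates and the electron-rich aryl group migrates onto it, giving an aroylpalladium species. The boronate formed from 7 and K2CO3 transfers the pyrrol-2-yl group to palladium, and reductive elimination forms the second C–C bond, releases ketone 8 and returns zerovalent palladium. No ring is closed and no stereocentre is created, so the only selectivity needed is chemoselectivity for the ketone over the direct biaryl and over protodeboronation of 7. The donor-substituted, ortho-methoxy arylpalladium intermediate should insert CO quickly and transmetalate slowly, the sparingly soluble K2CO3 in anisole keeps the boronate concentration low, and the Boc group tempers the pyrrole so that its C–B bond lasts long enough to react. The site of the ketone on ring A is fixed by the position of iodine, and neither an acid chloride nor a Lewis acid meets the pyrrole; any Boc lost under the basic conditions would give 9 directly, which is harmless.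

Step 4
Reactants: 8 tert-butyl 2-[2,4-dimethoxy-3-(4-methylpentyl)benzoyl]pyrrole-1-carboxylate
Product: 9 [2,4-dimethoxy-3-(4-methylpentyl)phenyl](1H-pyrrol-2-yl)methanone
Conditions: NaOMe (cat.), MeOH/THF, rt
Reagents that add atoms: none
Why: Methanolysis of an activated carbamate (nucleophilic acyl substitution); methoxide adds to the Boc carbonyl, the 2-aroylpyrrolide is a good leaving group and is reprotonated by methanol, and the methyl ethers and the non-enolisable ketone should be inert.

Step 5
Reactants: 9 [2,4-dimethoxy-3-(4-methylpentyl)phenyl](1H-pyrrol-2-yl)methanone
Product: 10 (4,5-dichloro-1H-pyrrol-2-yl)[2,4-dimethoxy-3-(4-methylpentyl)phenyl]methanone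
Conditions: SO2Cl2 (2.05 equiv), CH2Cl2, −20 to 0 °C
Reagents that add atoms: sulfuryl chloride, O=S(=O)(Cl)Cl
Why: Electrophilic aromatic chlorination of a 2-acylpyrrole; the acyl group leaves C4 and the free alpha position C5 as the reactive sites and shields C3, so two equivalents should fill C4 and C5, while ring A is less nucleophilic than the pyrrole because of its carbonyl group and its twisted C2 methoxy group.

Step 6
Reactants: 10 (4,5-dichloro-1H-pyrrol-2-yl)[2,4-dimethoxy-3-(4-methylpentyl)phenyl]methanone
Product: 11 (4,5-dichloro-1H-pyrrol-2-yl)[2,4-dihydroxy-3-(4-methylpentyl)phenyl]methanone
Conditions: BBr3 (5 equiv), CH2Cl2, −78 °C to rt; then H2O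
Reagents that add atoms: none
Why: Lewis-acid ether cleavage; boron coordinates each methoxy oxygen, bromide removes the methyl group by SN2 and the aryloxyboranes are hydrolysed on work-up, with chelation to the ketone assisting the C2 ether, while the C–Cl bonds, the ketone and the pyrrole should be untouched.

Compound list

1 | 1,3-dimethoxybenzene | COc1cccc(OC)c1 | starting material
2 | 1-bromo-4-methylpentane | CC(C)CCCBr | starting material
3 | 2,6-dimethoxyphenyllithium | [Li]c1c(OC)cccc1OC | intermediate (not isolated)
4 | 1,3-dimethoxy-2-(4-methylpentyl)benzene | CC(C)CCCc1c(OC)cccc1OC | intermediate
5 | 1-iodo-2,4-dimethoxy-3-(4-methylpentyl)benzene | CC(C)CCCc1c(OC)ccc(I)c1OC | intermediate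
6 | carbon monoxide | [C-]#[O+] | starting material
7 | N-Boc-pyrrol-2-ylboronic acid, [1-(tert-butoxycarbonyl)-1H-pyrrol-2-yl]boronic acid | OB(O)c1cccn1C(=O)OC(C)(C)C | starting material
8 | tert-butyl 2-[2,4-dimethoxy-3-(4-methylpentyl)benzoyl]pyrrole-1-carboxylate | CC(C)CCCc1c(OC)ccc(C(=O)c2cccn2C(=O)OC(C)(C)C)c1OC | intermediate
9 | [2,4-dimethoxy-3-(4-methylpentyl)phenyl](1H-pyrrol-2-yl)methanone | CC(C)CCCc1c(OC)ccc(C(=O)c2ccc[nH]2)c1OC | intermediate
10 | (4,5-dichloro-1H-pyrrol-2-yl)[2,4-dimethoxy-3-(4-methylpentyl)phenyl]methanone | CC(C)CCCc1c(OC)ccc(C(=O)c2cc(Cl)c(Cl)[nH]2)c1OC | intermediate
11 | (4,5-dichloro-1H-pyrrol-2-yl)[2,4-dihydroxy-3-(4-methylpentyl)phenyl]methanone | CC(C)CCCc1c(O)ccc(C(=O)c2cc(Cl)c(Cl)[nH]2)c1O | target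

Total step count: 6. Longest linear sequence: 6 steps (1 to 4 to 5 to 8 to 9 to 10 to 11).

Least certain steps

**Step 3 (key step).** The most likely failure is that transfer of the pyrrolyl group to the arylpalladium intermediate outruns CO insertion, giving direct biaryl coupling. The other is that protodeboronation consumes 7 before it can transmetalate; both processes are fast for 2-heteroaryl boron compounds under basic conditions.
Fallback: the route would set out from 5 and come back at 9, avoiding palladium, CO and boron. Iodine–magnesium exchange with i-PrMgCl·LiCl in THF at 0 °C should give [2,4-dimethoxy-3-(4-methylpentyl)phenyl]magnesium chloride F1. Trapping with morpholine-4-carbonyl chloride should give [2,4-dimethoxy-3-(4-methylpentyl)phenyl](morpholin-4-yl)methanone F2. Vilsmeier–Haack aroylation of pyrrole with F2 (POCl3, then pyrrole in 1,2-dichloroethane, then aqueous NaOAc with heating) should give 9 directly, so step 4 is skipped.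

**Step 5.** The most likely failure is loss of site selectivity: chlorination spilling onto ring A C5, which is activated by both methoxy groups, or onto pyrrole C3, together with incomplete second chlorination, giving mixtures that are hard to separate.
Fallback: the route would set out from 4 and come back at 10, with the chlorines brought in already attached. Commercial 4,5-dichloro-1H-pyrrole-2-carboxylic acid would be converted with oxalyl chloride and catalytic DMF into 4,5-dichloro-1H-pyrrole-2-carbonyl chloride F3. Friedel–Crafts acylation of 4 with F3 and AlCl3 in CH2Cl2 at 0 °C should take place at the position ortho to one methoxy group and para to the other. Any material that loses the ortho methyl group under AlCl3 would converge on 11 in step 6.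

**Step 1.** The most likely failure is elimination of HBr from 2 by the strongly basic aryllithium, combined with sluggish substitution by the aggregated organolithium, which returns 1 after work-up.
Fallback: the route would set out from 1 and come back at 4, replacing alkylation by carbonyl addition. Intermediate 3, generated as in step 1, would be added to 4-methylpentanal to give racemic 1-(2,6-dimethoxyphenyl)-4-methylpentan-1-ol F4. Ionic hydrogenation of this doubly ortho-oxygenated benzylic alcohol with Et3SiH and TFA in CH2Cl2 should give 4.

**Step 6.** The most likely failure is incomplete cleavage of the C4 ether, which has no chelation assistance and is flanked by the chain, together with slow acid-mediated degradation of the dichloropyrrole ketone if the exposure is prolonged.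
Fallback: the route would set out from 9 and come back at 11, moving the harsh ether cleavage ahead of the chlorination and ending with a mild methanolysis. BBr3 on the halogen-free and more robust 9 should give [2,4-dihydroxy-3-(4-methylpentyl)phenyl](1H-pyrrol-2-yl)methanone F5. Ac2O in pyridine should give 2-(4-methylpentyl)-4-(1H-pyrrole-2-carbonyl)-1,3-phenylene diacetate F6, in which the acetates also deactivate ring A. SO2Cl2 (2 equiv) should give 4-(4,5-dichloro-1H-pyrrole-2-carbonyl)-2-(4-methylpentyl)-1,3-phenylene diacetate F7, and K2CO3 in MeOH should then release 11.

## Further compounds

F1 | step 3 | [2,4-dimethoxy-3-(4-methylpentyl)phenyl]magnesium chloride | CC(C)CCCc1c(OC)ccc([Mg]Cl)c1OC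
F2 | step 3 | [2,4-dimethoxy-3-(4-methylpentyl)phenyl](morpholin-4-yl)methanone | CC(C)CCCc1c(OC)ccc(C(=O)N2CCOCC2)c1OC
F3 | step 5 | 4,5-dichloro-1H-pyrrole-2-carbonyl chloride | O=C(Cl)c1cc(Cl)c(Cl)[nH]1
F4 | step 1 | 1-(2,6-dimethoxyphenyl)-4-methylpentan-1-ol (racemic) | CC(C)CCC(O)c1c(OC)cccc1OC
F5 | step 6 | [2,4-dihydroxy-3-(4-methylpentyl)phenyl](1H-pyrrol-2-yl)methanone | CC(C)CCCc1c(O)ccc(C(=O)c2ccc[nH]2)c1O
F6 | step 6 | 2-(4-methylpentyl)-4-(1H-pyrrole-2-carbonyl)-1,3-phenylene diacetate | CC(C)CCCc1c(OC(C)=O)ccc(C(=O)c2ccc[nH]2)c1OC(C)=O
F7 | step 6 | 4-(4,5-dichloro-1H-pyrrole-2-carbonyl)-2-(4-methylpentyl)-1,3-phenylene diacetate | CC(C)CCCc1c(OC(C)=O)ccc(C(=O)c2cc(Cl)c(Cl)[nH]2)c1OC(C)=O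
A1 | alternative 1 | (4,5-dichloro-1-tosyl-1H-pyrrol-2-yl)[2,4-dihydroxy-3-(4-methylpentyl)phenyl]methanone | CC(C)CCCc1c(O)ccc(C(=O)c2cc(Cl)c(Cl)n2S(=O)(=O)c2ccc(C)cc2)c1O
A2 | alternative 1 | 1-methoxy-2-(4-methylpentyl)-1,3-bis(trimethylsilyloxy)buta-1,3-diene (double-bond geometry unspecified) | COC(O[Si](C)(C)C)=C(CCCC(C)C)C(=C)O[Si](C)(C)C
A3 | alternative 1 | 1-(4,5-dichloro-1-tosyl-1H-pyrrol-2-yl)prop-2-yn-1-one | C#CC(=O)c1cc(Cl)c(Cl)n1S(=O)(=O)c1ccc(C)cc1
A4 | alternative 2 | (4,5-dichloro-1H-pyrrol-2-yl)[2,4-dimethoxy-3-(4-methylpentyl)phenyl]methanone | CC(C)CCCc1c(OC)ccc(C(=O)c2cc(Cl)c(Cl)[nH]2)c1OC
A5 | alternative 2 | 2,3-dichloro-6-[2,4-dimethoxy-3-(4-methylpentyl)phenyl]pyridine 1-oxide | CC(C)CCCc1c(OC)ccc(-c2ccc(Cl)c(Cl)[n+]2[O-])c1OC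
A6 | alternative 3 | (4-chloro-1H-pyrrol-2-yl)[2,4-dimethoxy-3-(4-methylpentyl)phenyl]methanone | CC(C)CCCc1c(OC)ccc(C(=O)c2cc(Cl)c[nH]2)c1OC
A7 | alternative 3 | 2-amino-1-[2,4-dimethoxy-3-(4-methylpentyl)phenyl]ethan-1-one hydrochloride | CC(C)CCCc1c(OC)ccc(C(=O)CN)c1OC.Cl
A8 | alternative 3 | 2-chloro-1,3-bis(dimethylamino)trimethinium hexafluorophosphate | CN(C)C=C(Cl)C=[N+](C)C.F[P-](F)(F)(F)(F)F
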